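**Retrosynthetic overview**
1. Target ⇐ its tris-MOM ether; global acetal hydrolysis is the last step.
2. Pyranone C ring and the C3–prenyl bond ⇐ one Pd(0)-catalysed O→C prenyl-transfer cycloisomerisation of an o-(prenyloxy)aryl ynone. This is the only ring-forming step; the A and B rings are carried intact from resorcinol.
3. Ynone ⇐ A-ring aldehyde + B-ring arylacetylene (acetylide addition, then MnO2).
4. A-ring aldehyde ⇐ resorcinol: bis-MOM protection, Ir-catalysed meta C–H borylation/oxidation (third oxygen), ortho-formylation, O-prenylation.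
5. B-ring alkyne ⇐ resorcinol: O-methylation, 4,6-diiodination, mono-metalation/hydroxylation, MOM protection, Pd-catalysed ethynylation.

Assumption: the target has no stereocentre and no stereogenic double bond, so there is no enantiomer to control; the only stereocentre in the route (the carbinol of 14) is made racemic and removed by oxidation in step 12.

**A-ring branch**

Step 1
Reactants: 1, resorcinol
Product: 2, 1,3-bis(methoxymethoxy)benzene
Conditions: MOMCl (2.5 eq), i-Pr2NEt (3 eq), CH2Cl2, 0 °C → rt
Reagents that add atoms: chloromethyl methyl ether (MOMCl), COCCl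
Why: Standard O-alkylation of both phenols (Williamson-type acetal formation); MOM tolerates every later basic, organometallic and Pd step and is removed by mild acid at the end.

Step 2
Reactants: 2, 1,3-bis(methoxymethoxy)benzene
Product: 3, 2-[3,5-bis(methoxymethoxy)phenyl]-4,4,5,5-tetramethyl-1,3,2-dioxaborolane
Conditions: B2pin2 (0.7 eq), [Ir(OMe)(cod)]2 (1 mol %), dtbpy (2 mol %), THF, 80 °C
Reagents that add atoms: bis(pinacolato)diboron, CC1(C)OB(OC1(C)C)B1OC(C)(C)C(C)(C)O1
Why: Sterically controlled Ir-catalysed aromatic C–H borylation; C5–H is the only C–H without an ortho substituent, so the boron goes meta to both oxygens and sets the 1,3,5-trioxygenation pattern.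

Step 3
Reactants: 3, the arylboronate
Product: 4, 3,5-bis(methoxymethoxy)phenol
Conditions: 30% H2O2, aq NaOH, THF, 0 °C → rt; NH4Cl work-up
Reagents that add atoms: hydrogen peroxide, OO
Why: Oxidation of the aryl boronate (B→O 1,2-aryl shift) under basic conditions, to which MOM acetals are inert.

Step 4
Reactants: 4, 3,5-bis(methoxymethoxy)phenol
Product: 5, 2-hydroxy-4,6-bis(methoxymethoxy)benzaldehyde
Conditions: MgCl2 (2.5 eq), Et3N (4 eq), (CH2O)n (6 eq), MeCN, reflux
Reagents that add atoms: paraformaldehyde (formaldehyde), C=O
Why: Casnati–Skattebøl ortho-formylation delivers formaldehyde only to a carbon ortho to the magnesium phenoxide (the two ortho sites are equivalent), so the site between the two OMOM groups is untouched.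

Step 5
Reactants: 5, 2-hydroxy-4,6-bis(methoxymethoxy)benzaldehyde; 6, prenyl bromide (1-bromo-3-methylbut-2-ene)
Product: 7, 2,4-bis(methoxymethoxy)-6-[(3-methylbut-2-en-1-yl)oxy]benzaldehyde
Conditions: K2CO3 (2 eq), DMF, rt → 45 °C
Reagents that add atoms: prenyl bromide (6), CC(C)=CCBr
Why: Williamson O-alkylation of the chelated phenol in a polar aprotic solvent gives the SN2 (O-prenyl) ether; the temperature is far below that needed for Claisen rearrangement.

**B-ring branch**

Step 6
Reactants: 1, resorcinol
Product: 8, 1,3-dimethoxybenzene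
Conditions: Me2SO4 (2.3 eq), K2CO3, acetone, reflux
Reagents that add atoms: dimethyl sulfate, COS(=O)(=O)OC
Why: Classical exhaustive O-methylation of a phenol; these two methyl ethers are the 2'- and 4'-OMe groups of the target.

Step 7
Reactants: 8, 1,3-dimethoxybenzene
Product: 9, 1,5-diiodo-2,4-dimethoxybenzene
Conditions: NIS (2.2 eq), TFA (0.3 eq), MeCN, rt → 40 °C
Reagents that add atoms: N-iodosuccinimide, O=C1CCC(=O)N1I
Why: Electrophilic aromatic iodination occurs twice at the ortho/para-activated, unhindered 4- and 6-positions; the position between the two methoxy groups is too hindered.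

Step 8
Reactants: 9, 1,5-diiodo-2,4-dimethoxybenzene
Product: 10, 5-iodo-2,4-dimethoxyphenol
Conditions: i-PrMgCl·LiCl (1.05 eq), THF, −20 → 0 °C; B(OMe)3, −78 °C → rt; then 30% H2O2, aq NaOH, 0 °C
Reagents that add atoms: hydrogen peroxide, OO
Why: Mono iodine–magnesium exchange (the first aryl-Mg deactivates the ring toward a second exchange, and the remaining iodide is meta so no aryne forms), then borate formation and oxidation to the phenol.

Step 9
Reactants: 10, 5-iodo-2,4-dimethoxyphenol
Product: 11, 1-iodo-2,4-dimethoxy-5-(methoxymethoxy)benzene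
Conditions: MOMCl (1.3 eq), i-Pr2NEt, CH2Cl2, 0 °C → rt
Reagents that add atoms: chloromethyl methyl ether (MOMCl), COCCl
Why: Routine phenol protection, so that no proton source is present in steps 11 and 13 and all three protecting groups come off together.

Step 10
Reactants: 11, the aryl iodide; 12, ethynylmagnesium bromide
Product: 13, 1-ethynyl-2,4-dimethoxy-5-(methoxymethoxy)benzene
Conditions: 12 (2 eq), ZnBr2 (2 eq), THF, 0 °C; then 11, Pd(PPh3)4 (5 mol %), rt
Reagents that add atoms: ethynylmagnesium bromide (12), C#C[Mg]Br
Why: Negishi cross-coupling of ethynylzinc bromide with an aryl iodide gives the terminal arylacetylene directly, without copper (no Glaser dimer) and without a silyl deprotection.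

**Union and endgame**

Step 11
Reactants: 13, the arylacetylene; 7, the A-ring aldehyde
Product: 14, rac-1-[2,4-bis(methoxymethoxy)-6-(3-methylbut-2-enyloxy)phenyl]-3-[2,4-dimethoxy-5-(methoxymethoxy)phenyl]prop-2-yn-1-ol
Conditions: 13, n-BuLi (1.0 eq), THF, −78 °C; then 7, −78 → 0 °C; NaHCO3 work-up, Et3N-deactivated silica
Reagents that add atoms: none
Why: 1,2-Addition of a lithium acetylide to a non-enolisable aldehyde; the new carbinol centre is racemic and is erased in step 12, and the very ionisable alcohol is kept away from acid.

Step 12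
Reactants: 14, the propargylic alcohol
Product: 15, 1-[2,4-bis(methoxymethoxy)-6-(3-methylbut-2-enyloxy)phenyl]-3-[2,4-dimethoxy-5-(methoxymethoxy)phenyl]prop-2-yn-1-one
Conditions: activated MnO2 (15 eq), CH2Cl2, rt
Reagents that add atoms: none
Why: Neutral MnO2 oxidation of a benzylic/propargylic alcohol to the ynone leaves the MOM acetals and the prenyl ether untouched.

Step 13
Reactants: 15, the o-(prenyloxy)aryl ynone
Product: 16, 2-[2,4-dimethoxy-5-(methoxymethoxy)phenyl]-5,7-bis(methoxymethoxy)-3-(3-methylbut-2-en-1-yl)-4H-chromen-4-one
Conditions: Pd(PPh3)4 (5 mol %), 4 Å MS, dry THF (0.05 M), 60 °C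
Reagents that add atoms: none (isomerisation, C28H34O10 → C28H34O10)
Why: Proposed new method: Pd(0) ionises the aryl prenyl ether, which becomes a good leaving group only once the ortho-acyl group is present, giving a [(η3-prenyl)PdL2]+ / o-acylphenoxide ion pair with no proton source; the phenoxide adds 6-endo to the ynone β-carbon (the mode that gives a stabilised allenolate or C3–Pd vinyl species under aprotic conditions), and the hindered C3 nucleophile is then coupled irreversibly to the unsubstituted CH2 terminus of the π-prenyl ligand, closing the pyranone and forming the C3–prenyl bond with linear selectivity while regenerating Pd(0). The closest known reaction types are the Pd(0)-catalysed cyclisation of allyl o-alkynylphenyl ethers to 3-allylbenzofurans and Pd-catalysed alkoxy-allylation of activated π-systems (Tsuji–Trost capture of an oxa-Michael enolate); a 6-endo ynone version with a prenyl group has not been shown.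

Step 14
Reactants: 16, the tris-MOM flavone
Product: 17, Artoindonesianin R, 5,7-dihydroxy-2-(5-hydroxy-2,4-dimethoxyphenyl)-3-(3-methylbut-2-en-1-yl)-4H-chromen-4-one
Conditions: 3 M aq HCl / MeOH / THF (1:4:1), 40 °C, monitored and stopped at full conversion
Reagents that add atoms: none
Why: Acid-catalysed acetal hydrolysis removes all three MOM groups while the aryl methyl ethers are stable; there is no phenol positioned to cyclise onto the prenyl group (2'-position is OMe), so the side chain survives mild acid.

**Compound list**
1 | resorcinol | Oc1cccc(O)c1 | starting material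
2 | 1,3-bis(methoxymethoxy)benzene | COCOc1cccc(OCOC)c1 | intermediate
3 | 2-[3,5-bis(methoxymethoxy)phenyl]-4,4,5,5-tetramethyl-1,3,2-dioxaborolane | COCOc1cc(OCOC)cc(c1)B1OC(C)(C)C(C)(C)O1 | intermediate
4 | 3,5-bis(methoxymethoxy)phenol | COCOc1cc(O)cc(OCOC)c1 | intermediate
5 | 2-hydroxy-4,6-bis(methoxymethoxy)benzaldehyde | COCOc1cc(O)c(C=O)c(OCOC)c1 | intermediate
6 | prenyl bromide (1-bromo-3-methylbut-2-ene) | CC(C)=CCBr | starting material
7 | 2,4-bis(methoxymethoxy)-6-[(3-methylbut-2-en-1-yl)oxy]benzaldehyde | COCOc1cc(OCC=C(C)C)c(C=O)c(OCOC)c1 | intermediate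
8 | 1,3-dimethoxybenzene | COc1cccc(OC)c1 | intermediate
9 | 1,5-diiodo-2,4-dimethoxybenzene | COc1cc(OC)c(I)cc1I | intermediate
10 | 5-iodo-2,4-dimethoxyphenol | COc1cc(OC)c(I)cc1O | intermediate
11 | 1-iodo-2,4-dimethoxy-5-(methoxymethoxy)benzene | COCOc1cc(I)c(OC)cc1OC | intermediate
12 | ethynylmagnesium bromide | C#C[Mg]Br | starting material
13 | 1-ethynyl-2,4-dimethoxy-5-(methoxymethoxy)benzene | C#Cc1cc(OCOC)c(OC)cc1OC | intermediate
14 | rac-1-[2,4-bis(methoxymethoxy)-6-(prenyloxy)phenyl]-3-[2,4-dimethoxy-5-(methoxymethoxy)phenyl]prop-2-yn-1-ol | OC(C#Cc1cc(OCOC)c(OC)cc1OC)c1c(OCOC)cc(OCOC)cc1OCC=C(C)C | intermediate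
15 | 1-[2,4-bis(methoxymethoxy)-6-(prenyloxy)phenyl]-3-[2,4-dimethoxy-5-(methoxymethoxy)phenyl]prop-2-yn-1-one | O=C(C#Cc1cc(OCOC)c(OC)cc1OC)c1c(OCOC)cc(OCOC)cc1OCC=C(C)C | intermediate
16 | 2-[2,4-dimethoxy-5-(methoxymethoxy)phenyl]-5,7-bis(methoxymethoxy)-3-(3-methylbut-2-en-1-yl)-4H-chromen-4-one | COCOc1cc(OCOC)c2c(c1)oc(-c1cc(OCOC)c(OC)cc1OC)c(CC=C(C)C)c2=O | intermediate
17 | Artoindonesianin R (achiral) | COc1cc(OC)c(-c2oc3cc(O)cc(O)c3c(=O)c2CC=C(C)C)cc1O | target

**Totals**
Total step count: 14.
Longest linear sequence: 9 steps (steps 1–5 then 11–14; the B-ring branch, steps 6–10 then 11–14, is also 9).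

**Three steps most likely to fail**
1. Step 13 (proposed new Pd(0) prenyl-transfer cycloisomerisation). Risks are 3-H flavone from adventitious protons, the reverse-prenyl (1,1-dimethylallyl) isomer, A-ring C-prenylation, and the 5-exo aurone. Fallback with known chemistry: alkylate 5 with MeI instead of prenyl bromide and carry the o-methoxy ynone through steps 11–12. Then run an ICl iodocyclisation (CH2Cl2, −78 °C) to the 3-iodoflavone, followed by Pd-catalysed Stille coupling with tributyl(3-methylbut-2-enyl)stannane (or α-selective Suzuki coupling with prenyl-Bpin) to reach 16. This costs one extra step (15 total, longest linear sequence 10).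
2. Step 10 (direct ethynylation). Risks are double arylation to the diarylacetylene or incomplete transmetalation. Fallback: abandon cross-coupling for C1 homologation — convert 11 to the aldehyde (i-PrMgCl·LiCl, then DMF) and treat it with the Ohira–Bestmann reagent (K2CO3, MeOH) to give 13.
3. Step 14 (acidic removal of three MOM groups next to a prenyl group). Risks are hydration or MeOH addition to the alkene, or carbonyl-assisted cyclisation. Fallback: change the protecting-group strategy to TIPS ethers on all three phenols (TIPSCl in steps 1 and 9) and finish with a fluoride deprotection (TBAF/AcOH, THF, 0 °C), so no acid is used.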